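**Strategy.** The 2,3-dihydrofuran ring (C13, C14, C15, O, C16; labdane numbering) is disconnected at O–C16. Its spiro carbon C13 carries two methylene arms, C14 and C16, so the ring is traced back to a spiro-cyclobutanone (C13–C14–C15(=O)–C16) in which C13 is not yet stereogenic. A catalyst-controlled Baeyer–Villiger oxidation inserts oxygen between C15 and C16 of the fully functionalised cyclobutanone (6β-acetate, 8β,17-epoxide and 19,20-lactone in place). One operation expands the four-membered carbocycle to the five-membered oxacycle and fixes C13. Reduction and dehydration of the γ-lactone then give the enol ether. The core comes from a Birch reductive alkylation and a lactone-tethered desymmetrising cyclopropanation.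

Key step: step 19

Remark on names: locants are labdane numbers (decalin C1–C10, side chain C11–C16, C17 on C8, C18/C19 on C4, C20 on C10); β is the face of C20.
Assumption: the sense of induction of the chiral catalysts in steps 4 and 19 is set by the choice of catalyst enantiomer; the antipode that gives the drawn product is meant.

Step 1
Reactants: 1 3,5-dimethoxybenzoic acid; 2 1-bromo-3-chloropropane
Product: 3 1-(3-chloropropyl)-3,5-dimethoxycyclohexa-2,5-diene-1-carboxylic acid
Conditions: Li, NH3(l)/THF, −78 °C; then 2, −78 °C; NH4Cl, careful acidification to pH 5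
Reagents that add atoms: none
Why: Birch reductive alkylation, in which the carboxylate-stabilised dienyl dianion should be alkylated at the ipso carbon by the C–Br end of 2, creating the still prochiral quaternary C10 with C20 as CO2H, C1–C3 as the chloropropyl arm and C6/C8 as enol ethers.

Step 2
Reactants: 3 1-(3-chloropropyl)-3,5-dimethoxycyclohexa-2,5-diene-1-carboxylic acid
Product: 4 [1-(3-chloropropyl)-3,5-dimethoxycyclohexa-2,5-dien-1-yl]methanol
Conditions: LiAlH4, Et2O, 0 °C to rt; Rochelle salt work-up
Reagents that add atoms: none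
Why: Hydride reduction of the carboxylic acid to the neopentyl alcohol (C20–OH), under which the enol ethers and the primary chloride should be inert.

Step 3
Reactants: 4 [1-(3-chloropropyl)-3,5-dimethoxycyclohexa-2,5-dien-1-yl]methanol; 5 glyoxylic acid chloride p-toluenesulfonylhydrazone
Product: 7 [1-(3-chloropropyl)-3,5-dimethoxycyclohexa-2,5-dien-1-yl]methyl diazoacetate, via tosylhydrazone ester 6 (not isolated)
Conditions: 5, PhNMe2, CH2Cl2, 0 °C; then Et3N, 0 °C to rt
Reagents that add atoms: none
Why: O-acylation followed by base-induced loss of sulfinate from the tosylhydrazone (Bamford–Stevens-type diazo formation) should give the diazoacetate without acid that would harm the enol ethers.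

Step 4
Reactants: 7 [1-(3-chloropropyl)-3,5-dimethoxycyclohexa-2,5-dien-1-yl]methyl diazoacetate
Product: 8 cyclopropane-fused δ-lactone (cyclopropane C4–C5–C6 on the β face; 6α-OMe; C8(OMe)=C9 enol ether; lactone C19(=O)–O–C20; 3-chloropropyl on C10)
Conditions: Rh2(5S-MEPY)4 (1 mol %), CH2Cl2, reflux, slow addition of 7
Reagents that add atoms: none
Why: Rh(II)-carboxamidate-catalysed intramolecular cyclopropanation, in which the carbenoid tethered through C20–O can reach only the syn face of an enol ether double bond (C4–C5 bond cis to C20, hence H5 trans to C20) and the chiral catalyst selects one of the two enantiotopic alkenes, setting C10 and C5.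

Step 5
Reactants: 8 cyclopropane-fused δ-lactone
Product: 10 bicyclic vinylogous ester lactone (ring B 6-methoxy-6-en-8-one; δ-lactone C4H2–C19(=O)–O–C20 cis-fused at C5/C10; 3-chloropropyl on C10), via cyclopropyl ketone 9 (not isolated)
Conditions: 0.1 M oxalic acid, THF–H2O, 0 °C; then DBU (excess), 0 °C to rt
Reagents that add atoms: water O
Why: Mild enol ether hydrolysis unmasks the C8 ketone, and an E1cB-type retro-Michael opening of the donor–acceptor cyclopropane (C7 enolate pushes, the ester-stabilised C4 carbanion leaves) should give the vinylogous ester with C8=O and C6–OMe fixed by the cyclopropanation.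

Step 6
Reactants: 10 bicyclic vinylogous ester lactone
Product: 11 silyl dienol ether (6-methoxy-8-triethylsilyloxy-6,8-diene) of 10
Conditions: TESOTf, Et3N, CH2Cl2, −78 to 0 °C
Reagents that add atoms: triethylsilyl trifluoromethanesulfonate CC[Si](CC)(CC)OS(=O)(=O)C(F)(F)F
Why: Soft enolisation and O-silylation at the α′ position (C9) masks the only ketone-type acidic site, so that the strong bases of steps 7 and 8 should deprotonate the lactone alone and no C9 enolate can attack the chloropropyl arm.

Step 7
Reactants: 11 silyl dienol ether of 10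
Product: 12 4-methyl lactone (C4 epimers; otherwise as 11)
Conditions: LDA, THF, −78 °C; MeI, −78 to −40 °C
Reagents that add atoms: iodomethane CI
Why: Lactone enolate alkylation should install C18 on C4, the configuration being irrelevant because C4 is enolised again in step 8.

Step 8
Reactants: 12 4-methyl lactone
Product: 14 tricyclic vinylogous ester (ring A closed; 4α-methyl; 19,20-olide; 5α-H; ring B 6-methoxy-6-en-8-one), via tricyclic silyl dienol ether 13 (not isolated)
Conditions: KHMDS, NaI (cat.), THF/DMPU, −78 °C to rt; then MeOH, K2CO3 (cat.), 0 °C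
Reagents that add atoms: none
Why: Intramolecular 6-exo-tet enolate alkylation should close ring A as the bridged bicyclo[3.3.1] lactone, the tether allowing attack on one enolate face only (C19 β, C18 α), and methanolysis of the silyl enol ether then returns the vinylogous ester.

Step 9
Reactants: 14 tricyclic vinylogous ester; 15 4-iodo-1-(trimethylsilyl)but-1-yne
Product: 16 9-[4-(trimethylsilyl)but-3-ynyl] vinylogous ester (C9 epimers)
Conditions: LDA, THF, −78 °C; then 15, HMPA, −78 to −20 °C
Reagents that add atoms: none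
Why: Stork–Danheiser α′-alkylation, in which the kinetic enolate can form only at C9 because C7 is vinylic and C4 is quaternary, should attach C11, C12, C13 and C16.

Step 10
Reactants: 16 9-alkylated vinylogous ester
Product: 19 9α-triethylsilyloxy-9β-[4-(trimethylsilyl)but-3-ynyl] vinylogous ester, via silyl dienol ether 17 (not isolated), via silyloxy epoxide 18 (not isolated)
Conditions: KHMDS, TESCl, THF, −78 °C; then DMDO, acetone/CH2Cl2, −78 to 0 °C
Reagents that add atoms: chlorotriethylsilane CC[Si](Cl)(CC)CC; dimethyldioxirane CC1(C)OO1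
Why: Rubottom oxidation, in which the tetrasubstituted C8=C9 silyl enol ether should be epoxidised from the α face anti to the axial C20 bridge and the 1,4-silyl shift then gives the 9α-silyloxy ketone with the side chain β.

Step 11
Reactants: 19 9α-silyloxy vinylogous ester
Product: 21 8-methyl-7-en-6-one (9α-OTES; silylbutynyl chain; 19,20-olide), via tertiary carbinol 20 (not isolated)
Conditions: MeLi, CeCl3, THF, −78 °C; then 1 M HCl, THF, 0 °C
Reagents that add atoms: methyllithium [Li]C; water O
Why: Stork–Danheiser transposition (1,2-addition of the organocerium to the vinylogous ester carbonyl, then acid hydrolysis and dehydration) should bring in C17 and turn C6 into the ketone, the hindered bridged lactone being spared.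

Step 12
Reactants: 21 8-methyl-7-en-6-one
Product: 23 6β-hydroxy-8(17)-ene (9α-OTES; but-3-ynyl chain; 19,20-olide), via exocyclic enone 22 (not isolated)
Conditions: KOtBu, tBuOH/THF, 0 °C; AcOH, −78 °C; then NaBH4, CeCl3·7H2O, MeOH, −40 °C
Reagents that add atoms: none
Why: Deconjugative kinetic α-protonation of the γ-deprotonated dienolate (the alkoxide also cleaves the alkynyl silane) should give the exocyclic β,γ-enone, and Luche reduction from the α face, the β face being blocked by the axial C19/C20 lactone bridge, sets the 6β-alcohol.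

Step 13
Reactants: 23 6β-hydroxy-8(17)-ene
Product: 24 8β,17-epoxy-6β-ol (9α-OTES; but-3-ynyl chain; 19,20-olide)
Conditions: VO(acac)2 (cat.), tBuOOH, CH2Cl2, 0 °C to rt
Reagents that add atoms: tert-butyl hydroperoxide CC(C)(C)OO
Why: Vanadium-catalysed hydroxyl-directed epoxidation, in which the axial homoallylic 6β-OH should deliver oxygen to the β face of the exocyclic alkene while the axial 9α-OTES shields the α face, sets C8 with O β and C17 α.

Step 14
Reactants: 24 8β,17-epoxy-6β-ol
Product: 25 6β-acetate of 24
Conditions: Ac2O, DMAP, Et3N, CH2Cl2, rt to 40 °C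
Reagents that add atoms: acetic anhydride CC(=O)OC(C)=O
Why: DMAP-catalysed acylation should esterify the hindered axial secondary alcohol under basic conditions that leave the epoxide, alkyne and tertiary silyl ether untouched.

Step 15
Reactants: 25 6β-acetate
Product: 26 6β-acetoxy-8β,17-epoxy-9α-hydroxy-9β-(but-3-ynyl) 19,20-olide
Conditions: TBAF, AcOH, THF, rt
Reagents that add atoms: none
Why: Fluoride desilylation frees the tertiary 9α-OH, and the acetic acid buffer should suppress Payne rearrangement of the epoxy alkoxide and acetate migration.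

Step 16
Reactants: 26 alkynol
Product: 27 9α,13-epoxy-13(16)-ene (spiro 2-methylenetetrahydrofuran at C9; 6β-OAc; 8β,17-epoxide; 19,20-olide)
Conditions: Ph3PAuNTf2 (2 mol %), CH2Cl2, 0 °C to rt; Et3N quench
Reagents that add atoms: none
Why: Gold(I)-catalysed 5-exo-dig hydroalkoxylation (cycloisomerisation) of the 4-alkynol should close the spiro tetrahydrofuran with retention at C9 and give the exocyclic enol ether.

Step 17
Reactants: 27 exocyclic enol ether
Product: 28 spiro-2,2-dichlorocyclobutanone (C13 spiro; C14 = CCl2; C15 = C=O; C16 = CH2; C13 epimers)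
Conditions: Cl2CHCOCl, Et3N, Et2O/hexane, 0 °C to rt, slow addition
Reagents that add atoms: dichloroacetyl chloride ClC(Cl)C(Cl)=O
Why: Ketene–alkene [2+2] cycloaddition of dichloroketene generated in situ, whose carbonyl carbon should bond to the CH2 terminus of the enol ether, builds the four-membered ring; the C13 configuration is uncontrolled and is erased in step 18.

Step 18
Reactants: 28 spiro-dichlorocyclobutanone
Product: 29 spiro-cyclobutanone (C13 not stereogenic; 6β-OAc; 8β,17-epoxide; 19,20-olide)
Conditions: Zn–Cu, NH4Cl, MeOH, rt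
Reagents that add atoms: none
Why: Reductive dechlorination of the α,α-dichloro ketone by zinc under near-neutral conditions should spare the epoxide and converge both C13 epimers of 28 on one 3,3-disubstituted cyclobutanone.

Step 19
Reactants: 29 spiro-cyclobutanone
Product: 31 spiro-γ-lactone (15,16-olide; C13 configured as in the target), via Criegee adduct 30 (not isolated)
Conditions: chiral phosphoric acid (3,3′-di(1-pyrenyl)-H8-BINOL phosphate, 10 mol %), 30% aq. H2O2, CHCl3, −40 °C
Reagents that add atoms: hydrogen peroxide OO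
Why: Hydrogen peroxide adds to the acid-activated C15 carbonyl to give the Criegee hydroxy-hydroperoxide, and a strain-driven 1,2-shift of one α-methylene from carbon to oxygen expels water and gives the γ-lactone. The closest known reaction type is the catalytic asymmetric Baeyer–Villiger desymmetrisation of prochiral 3-substituted cyclobutanones with aqueous H2O2 and a chiral Brønsted acid. No ring is closed; the C13–C14–C15–C16 carbocycle is enlarged by insertion of one oxygen between C15 and C16. The new stereocentre C13 is controlled by the catalyst, which holds the Criegee adduct in a chiral hydrogen-bonded ion pair and places either C14 or C16 antiperiplanar to the O–O bond; the nearest substrate stereocentre (C9) is three bonds from C15, so substrate bias should be small. The step needs migration of C16 and not C14, secured by the catalyst enantiomer, and chemoselectivity for the cyclobutanone over the acetate, the bridged δ-lactone and the epoxide, secured by ring strain and by the weak acid at low temperature.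

Step 20
Reactants: 31 spiro-γ-lactone
Product: 32 lactol (15-hydroxy-15,16-epoxide; C15 anomers)
Conditions: Sia2BH (from BH3·THF and 2-methylbut-2-ene), THF, 0 °C to rt; then H2O2, pH 7 buffer
Reagents that add atoms: none
Why: Partial reduction of a γ-lactone to the lactol with the hindered dialkylborane disiamylborane, which should react only very slowly with the acetate, the epoxide and the neopentyl bridged δ-lactone.

Step 21
Reactants: 32 lactol
Product: 34 target CNP0173713.2 (6β-acetoxy-8β,17:9α,13:15,16-triepoxylabd-14-en-19,20-olide), via lactol mesylate 33 (not isolated)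
Conditions: MsCl, Et3N, CH2Cl2, −40 °C to reflux
Reagents that add atoms: none
Why: Dehydration of the lactol through its mesylate (base-mediated elimination) should give the 2,3-dihydrofuran under basic conditions, avoiding the acid that would open the enol ether spiro-ether system to a furan.

Compound list
1 | 3,5-dimethoxybenzoic acid | COc1cc(cc(OC)c1)C(=O)O | starting material
2 | 1-bromo-3-chloropropane | ClCCCBr | starting material
3 | 1-(3-chloropropyl)-3,5-dimethoxycyclohexa-2,5-diene-1-carboxylic acid | OC(=O)C1(CCCCl)C=C(OC)CC(OC)=C1 | intermediate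
4 | [1-(3-chloropropyl)-3,5-dimethoxycyclohexa-2,5-dien-1-yl]methanol | OCC1(CCCCl)C=C(OC)CC(OC)=C1 | intermediate
5 | glyoxylic acid chloride p-toluenesulfonylhydrazone | Cc1ccc(cc1)S(=O)(=O)NN=CC(Cl)=O | starting material
6 | glyoxylate tosylhydrazone ester of 4 | Cc1ccc(cc1)S(=O)(=O)NN=CC(=O)OCC1(CCCCl)C=C(OC)CC(OC)=C1 | intermediate
7 | [1-(3-chloropropyl)-3,5-dimethoxycyclohexa-2,5-dien-1-yl]methyl diazoacetate | [N-]=[N+]=CC(=O)OCC1(CCCCl)C=C(OC)CC(OC)=C1 | intermediate
8 | cyclopropane-fused δ-lactone (C4–C5–C6 cyclopropane on the β face; 6α-OMe; 8-OMe-8-ene; 19,20-olide; 3-chloropropyl on C10) | COC1=C[C@]4(CCCCl)COC(=O)[C@H]2[C@@H]4[C@@]2(OC)C1 | intermediate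
9 | 8-oxo cyclopropane lactone (as 8 with C8 ketone and C9H2) | O=C1C[C@]4(CCCCl)COC(=O)[C@H]2[C@@H]4[C@@]2(OC)C1 | intermediate
10 | bicyclic vinylogous ester lactone (6-methoxy-6-en-8-one; cis-fused C4H2–C19(=O)–O–C20 lactone; 3-chloropropyl on C10) | COC1=CC(=O)C[C@]2(CCCCl)COC(=O)C[C@H]12 | intermediate
11 | 6-methoxy-8-triethylsilyloxy-6,8-diene lactone (silyl dienol ether of 10) | COC1=CC(O[Si](CC)(CC)CC)=C[C@]2(CCCCl)COC(=O)C[C@H]12 | intermediate
12 | 4-methyl derivative of 11 (C4 epimers) | COC1=CC(O[Si](CC)(CC)CC)=C[C@]2(CCCCl)COC(=O)C(C)[C@H]12 | intermediate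
13 | tricyclic silyl dienol ether (ring A closed; 4α-Me; 19,20-olide; 5α-H; 6-OMe-8-OTES-6,8-diene) | COC1=CC(O[Si](CC)(CC)CC)=C[C@]23CCC[C@](C)(C(=O)OC2)[C@H]13 | intermediate
14 | tricyclic vinylogous ester (4α-Me; 19,20-olide; 5α-H; 6-methoxy-6-en-8-one) | COC1=CC(=O)C[C@]23CCC[C@](C)(C(=O)OC2)[C@H]13 | intermediate
15 | 4-iodo-1-(trimethylsilyl)but-1-yne | C[Si](C)(C)C#CCCI | starting material
16 | 9-[4-(trimethylsilyl)but-3-ynyl] derivative of 14 (C9 epimers) | COC1=CC(=O)C(CCC#C[Si](C)(C)C)[C@]23CCC[C@](C)(C(=O)OC2)[C@H]13 | intermediate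
17 | 8-triethylsilyloxy-6,8-diene of 16 (tetrasubstituted silyl dienol ether) | COC1=CC(O[Si](CC)(CC)CC)=C(CCC#C[Si](C)(C)C)[C@]23CCC[C@](C)(C(=O)OC2)[C@H]13 | intermediate
18 | 8α,9α-epoxy-8-triethylsilyloxy-6-methoxy-6-ene (silyloxy epoxide) | COC1=C[C@@]2(O[Si](CC)(CC)CC)O[C@@]2(CCC#C[Si](C)(C)C)[C@]34CCC[C@](C)(C(=O)OC3)[C@H]14 | intermediate
19 | 9α-triethylsilyloxy-9β-[4-(trimethylsilyl)but-3-ynyl]-6-methoxy-6-en-8-one 19,20-olide | COC1=CC(=O)[C@](O[Si](CC)(CC)CC)(CCC#C[Si](C)(C)C)[C@]23CCC[C@](C)(C(=O)OC2)[C@H]13 | intermediate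
20 | 8-hydroxy-8-methyl-6-methoxy-6-ene carbinol (C8 epimers) | COC1=CC(C)(O)[C@](O[Si](CC)(CC)CC)(CCC#C[Si](C)(C)C)[C@]23CCC[C@](C)(C(=O)OC2)[C@H]13 | intermediate
21 | 8-methyl-7-en-6-one (9α-OTES; 9β-silylbutynyl; 19,20-olide) | O=C1C=C(C)[C@](O[Si](CC)(CC)CC)(CCC#C[Si](C)(C)C)[C@]23CCC[C@](C)(C(=O)OC2)[C@H]13 | intermediate
22 | 8(17)-en-6-one (9α-OTES; 9β-but-3-ynyl; 19,20-olide) | O=C1CC(=C)[C@](O[Si](CC)(CC)CC)(CCC#C)[C@]23CCC[C@](C)(C(=O)OC2)[C@H]13 | intermediate
23 | 6β-hydroxy-8(17)-ene (9α-OTES; 9β-but-3-ynyl; 19,20-olide) | O[C@@H]1CC(=C)[C@](O[Si](CC)(CC)CC)(CCC#C)[C@]23CCC[C@](C)(C(=O)OC2)[C@H]13 | intermediate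
24 | 8β,17-epoxy-6β-hydroxy (9α-OTES; 9β-but-3-ynyl; 19,20-olide) | O[C@@H]1C[C@@]2(CO2)[C@](O[Si](CC)(CC)CC)(CCC#C)[C@]23CCC[C@](C)(C(=O)OC2)[C@H]13 | intermediate
25 | 6β-acetoxy-8β,17-epoxy (9α-OTES; 9β-but-3-ynyl; 19,20-olide) | CC(=O)O[C@@H]1C[C@@]2(CO2)[C@](O[Si](CC)(CC)CC)(CCC#C)[C@]23CCC[C@](C)(C(=O)OC2)[C@H]13 | intermediate
26 | 6β-acetoxy-8β,17-epoxy-9α-hydroxy-9β-(but-3-ynyl) 19,20-olide | CC(=O)O[C@@H]1C[C@@]2(CO2)[C@](O)(CCC#C)[C@]23CCC[C@](C)(C(=O)OC2)[C@H]13 | intermediate
27 | 6β-acetoxy-8β,17:9α,13-diepoxy-13(16)-ene 19,20-olide (exocyclic enol ether) | CC(=O)O[C@@H]1C[C@@]2(CO2)[C@]2(CCC(=C)O2)[C@]23CCC[C@](C)(C(=O)OC2)[C@H]13 | intermediate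
28 | spiro-2,2-dichlorocyclobutanone (C14 = CCl2; C15 = C=O; C13 epimers) | CC(=O)O[C@@H]1C[C@@]2(CO2)[C@]2(CCC3(C(Cl)(Cl)C(=O)C3)O2)[C@]23CCC[C@](C)(C(=O)OC2)[C@H]13 | intermediate
29 | spiro-cyclobutanone (C13–C14H2–C15(=O)–C16H2) | CC(=O)O[C@@H]1C[C@@]2(CO2)[C@]2(CCC3(CC(=O)C3)O2)[C@]23CCC[C@](C)(C(=O)OC2)[C@H]13 | intermediate
30 | Criegee adduct (15-hydroxy-15-hydroperoxy cyclobutane) | CC(=O)O[C@@H]1C[C@@]2(CO2)[C@]2(CCC3(CC(O)(OO)C3)O2)[C@]23CCC[C@](C)(C(=O)OC2)[C@H]13 | intermediate
31 | 6β-acetoxy-8β,17:9α,13-diepoxy-labdane-19,20:15,16-diolide (spiro-γ-lactone) | CC(=O)O[C@@H]1C[C@@]2(CO2)[C@]2(CC[C@]3(CC(=O)OC3)O2)[C@]23CCC[C@](C)(C(=O)OC2)[C@H]13 | intermediate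
32 | 15-hydroxy-15,16-epoxide lactol (C15 anomers) | CC(=O)O[C@@H]1C[C@@]2(CO2)[C@]2(CC[C@]3(CC(O)OC3)O2)[C@]23CCC[C@](C)(C(=O)OC2)[C@H]13 | intermediate
33 | lactol 15-O-mesylate | CC(=O)O[C@@H]1C[C@@]2(CO2)[C@]2(CC[C@]3(CC(OS(C)(=O)=O)OC3)O2)[C@]23CCC[C@](C)(C(=O)OC2)[C@H]13 | intermediate
34 | CNP0173713.2 (6β-acetoxy-8β,17:9α,13:15,16-triepoxylabd-14-en-19,20-olide) | CC(=O)O[C@@H]1C[C@@]2(CO2)[C@]2(CC[C@]3(C=COC3)O2)[C@]23CCC[C@](C)(C(=O)OC2)[C@H]13 | target

Total step count: 21. Longest linear sequence: 21 steps (from 1).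

Steps most likely to fail

Step 19. The two diastereotopic α-methylene groups may be differentiated poorly, giving low selectivity at C13, or the acid may open the epoxide. Fallback: set out from 28 and use substrate control in place of catalyst control. The C13 epimer of 28 with the target configuration, matched dichlorocyclobutanone F1, is separated by chromatography; the other epimer is dechlorinated to 29 as in step 18 and recycled. F1 is oxidised with mCPBA/NaHCO3 in CH2Cl2 in a regioselective Baeyer–Villiger reaction in which the electron-poor CCl2 carbon does not migrate, so C16 migrates, to give the α,α-dichloro-γ-lactone F2. Zn–Cu/NH4Cl in MeOH then removes both chlorines and the route is rejoined at 31.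

Step 4. The catalyst may discriminate the enantiotopic enol ether double bonds insufficiently, or carbene dimerisation may compete. Fallback: set out from 7 and replace asymmetric catalysis by resolution. Rh2(OAc)4 gives the racemic cyclopropane, that is 8 together with the enantiomeric cyclopropane lactone F3. The conditions of step 5 carry the racemate through 9 and the enantiomeric cyclopropyl ketone F4 to racemic vinylogous ester, that is 10 with the enantiomeric vinylogous ester lactone F5. Preparative chromatography on a chiral stationary phase separates 10 from F5, and the route is rejoined at 10.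

Step 12. The dienolate may be protonated at the γ carbon, the β,γ-enone may reconjugate before it is reduced, or C5 may epimerise under the alkoxide. Fallback: set out from 21 and use the dienol acetate/borohydride route. K2CO3/MeOH removes the C-silyl group to give the terminal-alkyne enone F6. Isopropenyl acetate with catalytic TsOH gives the dienol acetate F7 (6-acetoxy-6,8(17)-diene). NaBH4 in EtOH/THF cleaves the acetate, the liberated dienolate is protonated at C7 to 22, and 22 is reduced in the same flask from the α face, so the route is rejoined at 23.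

Further compounds
F1 | step 19 | matched C13 epimer of spiro-dichlorocyclobutanone 28 | CC(=O)O[C@@H]1C[C@@]2(CO2)[C@]2(CC[C@]3(C(Cl)(Cl)C(=O)C3)O2)[C@]23CCC[C@](C)(C(=O)OC2)[C@H]13
F2 | step 19 | 14,14-dichloro spiro-γ-lactone | CC(=O)O[C@@H]1C[C@@]2(CO2)[C@]2(CC[C@]3(C(Cl)(Cl)C(=O)OC3)O2)[C@]23CCC[C@](C)(C(=O)OC2)[C@H]13
F3 | step 4 | enantiomer of cyclopropane lactone 8 | COC1=C[C@@]4(CCCCl)COC(=O)[C@@H]2[C@H]4[C@]2(OC)C1
F4 | step 4 | enantiomer of cyclopropyl ketone 9 | O=C1C[C@@]4(CCCCl)COC(=O)[C@@H]2[C@H]4[C@]2(OC)C1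
F5 | step 4 | enantiomer of vinylogous ester lactone 10 | COC1=CC(=O)C[C@@]2(CCCCl)COC(=O)C[C@@H]12
F6 | step 12 | 8-methyl-7-en-6-one with terminal alkyne (C-desilylated 21) | O=C1C=C(C)[C@](O[Si](CC)(CC)CC)(CCC#C)[C@]23CCC[C@](C)(C(=O)OC2)[C@H]13
F7 | step 12 | 6-acetoxy-6,8(17)-diene (dienol acetate) | CC(=O)OC1=CC(=C)[C@](O[Si](CC)(CC)CC)(CCC#C)[C@]23CCC[C@](C)(C(=O)OC2)[C@H]13
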